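**Plan**

- Retrosynthesis: the N–S bond of an N-tosyl precursor is cut last. The benzene ring is then opened at C1–C2 and C5–C6 (C1 carries the pyrrolyl ketone, C2 and C4 the hydroxyls, C3 the isohexyl chain).
- Enabling feature: ring atoms C2–C3–C4–C5 (O, alkyl, O, H) have the oxidation pattern of a 2-alkylacetoacetate and become a 1-methoxy-1,3-bis(silyloxy)diene. C6–C1 with the ketone on C1 are the alkyne of a pyrrolyl ynone.
- Further cuts: the C3–CH2 bond of the side chain (acetoacetate alkylation) and the acyl–alkyne bond (Weinreb amide plus ethynyl Grignard).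
- Forward: diene branch in steps 1–3; ynone branch in steps 4–6, with the acidic pyrrole N–H masked as the sulfonamide so it cannot quench the Grignard reagent or the silyl ketene acetal. The benzene ring, the only ring made, forms in step 7; step 8 frees the N–H.
- Stereochemistry: the target has no stereogenic unit. The racemic centres and enol-ether geometries met on the way are erased on aromatisation.

Key step: step 7

Remark: the target has no stereocentre and no stereogenic double bond, so it is achiral and the demand for a single enantiomer is met without any asymmetric step.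

**Route**

Step 1
Reactants: 1 methyl acetoacetate; 2 1-bromo-4-methylpentane
Product: 3 methyl 2-(4-methylpentyl)-3-oxobutanoate (racemic)
Conditions: NaH (1.0 equiv), 1 (1.2 equiv), THF/DMF, 0 °C; then 2, NaI (cat.), 60 °C
Reagents that add atoms: none
Why: Acetoacetic ester alkylation, in which the sodium enolate of 1 is C-alkylated by the unhindered primary bromide (SN2, iodide-assisted); a slight excess of 1 should hold back dialkylation, and the new centre is racemic and disappears in step 2.

Step 2
Reactants: 3 methyl 2-(4-methylpentyl)-3-oxobutanoate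
Product: 4 methyl (2Z)-2-(4-methylpentyl)-3-(trimethylsilyloxy)but-2-enoate
Conditions: Me3SiCl, Et3N, PhMe, rt; filtration under Ar
Reagents that add atoms: chlorotrimethylsilane, C[Si](C)(C)Cl
Why: Soft enolisation and O-silylation of a β-keto ester (silyl enol ether formation) should give the conjugated internal enol ether, the usual first stage of a Chan-type diene preparation; its geometry is of no consequence.

Step 3
Reactants: 4 methyl (2Z)-2-(4-methylpentyl)-3-(trimethylsilyloxy)but-2-enoate
Product: 5 (1Z)-1-methoxy-2-(4-methylpentyl)-1,3-bis(trimethylsilyloxy)buta-1,3-diene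
Conditions: LDA, THF, −78 °C; then Me3SiCl, −78 °C → rt; pentane, filtration under Ar, used crude
Reagents that add atoms: chlorotrimethylsilane, C[Si](C)(C)Cl
Why: Compound 4 has no α-proton, so LDA can only remove a γ-methyl proton, and O-silylation of the lithium dienolate (silyl ketene acetal formation) should give the 1,3-bis(silyloxy)diene; a non-aqueous work-up protects the labile ketene acetal.

Step 4
Reactants: 6 4,5-dichloro-1H-pyrrole-2-carboxylic acid
Product: 8 4,5-dichloro-N-methoxy-N-methyl-1H-pyrrole-2-carboxamide, via 4,5-dichloro-1H-pyrrole-2-carbonyl chloride 7 (not isolated)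
Conditions: (COCl)2, DMF (cat.), CH2Cl2, 0 °C → rt; concentrate; then MeNH(OMe)·HCl, pyridine, CH2Cl2, 0 °C → rt
Reagents that add atoms: N,O-dimethylhydroxylamine hydrochloride, CNOC.Cl
Why: Vilsmeier-type acid chloride formation followed by amidation (Weinreb amide synthesis); the dichlorinated pyrrole is too deactivated to self-acylate, and adding 7 to the amine with a mild base should outrun ketene-type dimerisation.

Step 5
Reactants: 8 4,5-dichloro-N-methoxy-N-methyl-1H-pyrrole-2-carboxamide
Product: 9 4,5-dichloro-N-methoxy-N-methyl-1-(4-methylbenzenesulfonyl)-1H-pyrrole-2-carboxamide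
Conditions: NaH, DMF, 0 °C; then TsCl, 0 °C → rt
Reagents that add atoms: 4-methylbenzenesulfonyl chloride, Cc1ccc(cc1)S(=O)(=O)Cl
Why: N-Sulfonylation of the sodium pyrrolide, which NaH should form cleanly from the acidic electron-poor N–H; the tosyl group removes the only acidic proton and is inert to acid and to Grignard reagents at low temperature.

Step 6
Reactants: 9 4,5-dichloro-N-methoxy-N-methyl-1-(4-methylbenzenesulfonyl)-1H-pyrrole-2-carboxamide; 10 ethynylmagnesium bromide
Product: 12 1-[4,5-dichloro-1-(4-methylbenzenesulfonyl)-1H-pyrrol-2-yl]prop-2-yn-1-one, via bromomagnesium hemiaminal chelate 11 (not isolated)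
Conditions: 10 (0.5 M in THF, 1.5 equiv), THF, −20 → 0 °C; inverse quench into ice-cold 1 M HCl; used promptly
Reagents that add atoms: none
Why: Weinreb ketone synthesis, in which chelate 11 should persist until the quench so that only one acetylide adds; pouring into cold acid protonates the released N,O-dimethylhydroxylamine before it can add to the terminal ynone.

Step 7
Reactants: 5 (1Z)-1-methoxy-2-(4-methylpentyl)-1,3-bis(trimethylsilyloxy)buta-1,3-diene; 12 1-[4,5-dichloro-1-(4-methylbenzenesulfonyl)-1H-pyrrol-2-yl]prop-2-yn-1-one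
Product: 14 [4,5-dichloro-1-(4-methylbenzenesulfonyl)-1H-pyrrol-2-yl][2,4-dihydroxy-3-(4-methylpentyl)phenyl]methanone, via methoxy bis(silyloxy) cyclohexa-1,4-diene cycloadduct 13 (not isolated)
Conditions: 5 (1.5 equiv), PhMe, 0 °C → rt; then 1 M aq HCl, THF, rt
Reagents that add atoms: none
Why: The electron-rich diene and the electron-poor ynone should combine in a normal-demand [4+2] cycloaddition, either concerted and asynchronous or as a Mukaiyama–Michael addition of the diene CH2 terminus to the alkyne β-carbon followed by collapse of the allenyl enolate onto the silyloxy(methoxy)carbenium carbon; both paths lead to the same 1,4-cyclohexadiene 13. The closest known reaction type is the Diels–Alder benzannulation of Chan- and Brassard-type oxygenated dienes with acetylenic esters and ketones, which gives resorcinol derivatives after eliminative aromatisation. The six-membered carbocycle, the only ring made, closes by this intermolecular [4+2] union forming C5–C6 and C1–C2 (in the stepwise limit the second bond forms by 6-exo-trig attack on the oxocarbenium carbon); acid then ionises the doubly allylic ketal carbon of 13, methanol leaves, the para CH2 loses a proton and both silyl ethers are hydrolysed to give 14. No stereocentre is created that persists, since the single sp3 ketal carbon of 13 and both enol-ether geometries vanish on aromatisation. The step needs regioselectivity only, namely the ketone ortho to the carbon derived from the ketene acetal; this is secured because the unsubstituted diene terminus has the largest HOMO coefficient and the terminal alkyne carbon the largest LUMO coefficient, so these two bond first, and the alkyl group on an inner diene carbon does not alter that polarisation. The N-tosyl group leaves no acidic proton to protodesilylate the diene and survives the acidic aromatisation.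

Step 8
Reactants: 14 [4,5-dichloro-1-(4-methylbenzenesulfonyl)-1H-pyrrol-2-yl][2,4-dihydroxy-3-(4-methylpentyl)phenyl]methanone
Product: 15 (4,5-dichloro-1H-pyrrol-2-yl)[2,4-dihydroxy-3-(4-methylpentyl)phenyl]methanone (target, CNP0317757.0)
Conditions: 2 M aq NaOH, 1,4-dioxane, rt → 40 °C; then 1 M HCl to pH 3
Reagents that add atoms: none
Why: Hydrolytic N-desulfonylation, in which hydroxide attacks sulfur and expels the well-stabilised dichloro-acylpyrrolide; working without methanol avoids methyl tosylate and hence O- or N-methylation, the phenoxides and aryl chlorides should be inert, and acidification returns the neutral target.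

**Compound list**

1 | methyl acetoacetate | COC(=O)CC(C)=O | starting material
2 | 1-bromo-4-methylpentane | CC(C)CCCBr | starting material
3 | methyl 2-(4-methylpentyl)-3-oxobutanoate (racemic) | COC(=O)C(CCCC(C)C)C(C)=O | intermediate
4 | methyl (2Z)-2-(4-methylpentyl)-3-(trimethylsilyloxy)but-2-enoate (one geometry drawn) | COC(=O)/C(CCCC(C)C)=C(/C)O[Si](C)(C)C | intermediate
5 | (1Z)-1-methoxy-2-(4-methylpentyl)-1,3-bis(trimethylsilyloxy)buta-1,3-diene (one geometry drawn) | C=C(O[Si](C)(C)C)/C(CCCC(C)C)=C(/OC)O[Si](C)(C)C | intermediate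
6 | 4,5-dichloro-1H-pyrrole-2-carboxylic acid | OC(=O)c1cc(Cl)c(Cl)[nH]1 | starting material
7 | 4,5-dichloro-1H-pyrrole-2-carbonyl chloride (not isolated) | O=C(Cl)c1cc(Cl)c(Cl)[nH]1 | intermediate
8 | 4,5-dichloro-N-methoxy-N-methyl-1H-pyrrole-2-carboxamide | CON(C)C(=O)c1cc(Cl)c(Cl)[nH]1 | intermediate
9 | 4,5-dichloro-N-methoxy-N-methyl-1-(4-methylbenzenesulfonyl)-1H-pyrrole-2-carboxamide | CON(C)C(=O)c1cc(Cl)c(Cl)n1S(=O)(=O)c1ccc(C)cc1 | intermediate
10 | ethynylmagnesium bromide | C#C[Mg]Br | starting material
11 | bromomagnesium 1-[4,5-dichloro-1-(4-methylbenzenesulfonyl)-1H-pyrrol-2-yl]-1-[methoxy(methyl)amino]prop-2-yn-1-olate (racemic, not isolated) | CON(C)C(O[Mg]Br)(C#C)c1cc(Cl)c(Cl)n1S(=O)(=O)c1ccc(C)cc1 | intermediate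
12 | 1-[4,5-dichloro-1-(4-methylbenzenesulfonyl)-1H-pyrrol-2-yl]prop-2-yn-1-one | C#CC(=O)c1cc(Cl)c(Cl)n1S(=O)(=O)c1ccc(C)cc1 | intermediate
13 | [4,5-dichloro-1-(4-methylbenzenesulfonyl)-1H-pyrrol-2-yl][6-methoxy-5-(4-methylpentyl)-4,6-bis(trimethylsilyloxy)cyclohexa-1,4-dien-1-yl]methanone (racemic, not isolated) | COC1(O[Si](C)(C)C)C(CCCC(C)C)=C(O[Si](C)(C)C)CC=C1C(=O)c1cc(Cl)c(Cl)n1S(=O)(=O)c1ccc(C)cc1 | intermediate
14 | [4,5-dichloro-1-(4-methylbenzenesulfonyl)-1H-pyrrol-2-yl][2,4-dihydroxy-3-(4-methylpentyl)phenyl]methanone | CC(C)CCCc1c(O)ccc(C(=O)c2cc(Cl)c(Cl)n2S(=O)(=O)c2ccc(C)cc2)c1O | intermediate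
15 | (4,5-dichloro-1H-pyrrol-2-yl)[2,4-dihydroxy-3-(4-methylpentyl)phenyl]methanone | CC(C)CCCc1c(O)ccc(C(=O)c2cc(Cl)c(Cl)[nH]2)c1O | target

**Step count**

Total: 8 steps. Longest linear sequence: 5 steps (6 → 8 → 9 → 12 → 14 → 15, or equally 1 → 3 → 4 → 5 → 14 → 15).

**Steps most likely to fail**

Step 7. The union may stop after the first C–C bond, with silyl transfer giving an open-chain Michael adduct instead of ring closure. The diene may also be protodesilylated before it reacts, or the terminal ynone may oligomerise. The fallback gives up the benzannulation and builds the aryl ketone bond by classical arene acylation. It sets out from bromide 2 and acid chloride 7 (made from 6 as in the first stage of step 4) and comes back at 15. Commercial 1,3-dimethoxybenzene is lithiated between the two methoxy groups (n-BuLi, THF, 0 °C → rt) and alkylated with 2 to give 1,3-dimethoxy-2-(4-methylpentyl)benzene F1. Friedel–Crafts acylation of F1 with 7 (AlCl3, CH2Cl2, 0 °C → rt) can only occur para to one methoxy group and ortho to the other, and should give (4,5-dichloro-1H-pyrrol-2-yl)[2,4-dimethoxy-3-(4-methylpentyl)phenyl]methanone F2. BBr3 (CH2Cl2, −78 °C → rt) then cleaves both methyl ethers to 15.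

Step 6. The liberated N,O-dimethylhydroxylamine or excess acetylide may add to the terminal ynone during the quench. The Grignard reagent may attack sulfur and strip the tosyl group, or addition to the hindered amide may stall. The fallback forms the ynone by oxidation, with no amine present; it sets out from 9 and comes back at 12. DIBAL-H (THF, −78 °C) reduces the Weinreb amide through the diisobutylaluminium hemiaminal of 9 F3 (not isolated). Rochelle-salt work-up releases 4,5-dichloro-1-(4-methylbenzenesulfonyl)-1H-pyrrole-2-carbaldehyde F4. Addition of 10 (THF, −78 → 0 °C) gives racemic 1-[4,5-dichloro-1-(4-methylbenzenesulfonyl)-1H-pyrrol-2-yl]prop-2-yn-1-ol F5, and MnO2 (CH2Cl2, rt) oxidises the propargylic alcohol to 12.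

Step 3. γ-Deprotonation may be incomplete, silylation may go partly to carbon, and the bis-silyl ketene acetal may hydrolyse on handling. The fallback uses a more robust Brassard-type diene with one silyl group fewer; it sets out from 3 and comes back at 14. Trimethyl orthoformate with catalytic H2SO4 in MeOH converts 3 into methyl (2E)-3-methoxy-2-(4-methylpentyl)but-2-enoate F6. LDA then Me3SiCl (THF, −78 °C) gives (1Z)-1,3-dimethoxy-2-(4-methylpentyl)-1-(trimethylsilyloxy)buta-1,3-diene F7. Cycloaddition with 12 under the conditions of step 7 passes through the dimethoxy silyloxy cyclohexa-1,4-diene cycloadduct F8 (not isolated). Acid then gives [4,5-dichloro-1-(4-methylbenzenesulfonyl)-1H-pyrrol-2-yl][2-hydroxy-4-methoxy-3-(4-methylpentyl)phenyl]methanone F9. BBr3 (CH2Cl2, −78 → 0 °C) cleaves the remaining methyl ether to 14.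

**Further compounds**

F1 | step 7 | 1,3-dimethoxy-2-(4-methylpentyl)benzene | COc1cccc(OC)c1CCCC(C)C
F2 | step 7 | (4,5-dichloro-1H-pyrrol-2-yl)[2,4-dimethoxy-3-(4-methylpentyl)phenyl]methanone | COc1ccc(C(=O)c2cc(Cl)c(Cl)[nH]2)c(OC)c1CCCC(C)C
F3 | step 6 | diisobutylaluminium [4,5-dichloro-1-(4-methylbenzenesulfonyl)-1H-pyrrol-2-yl][methoxy(methyl)amino]methanolate (racemic, not isolated) | CON(C)C(O[Al](CC(C)C)CC(C)C)c1cc(Cl)c(Cl)n1S(=O)(=O)c1ccc(C)cc1
F4 | step 6 | 4,5-dichloro-1-(4-methylbenzenesulfonyl)-1H-pyrrole-2-carbaldehyde | O=Cc1cc(Cl)c(Cl)n1S(=O)(=O)c1ccc(C)cc1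
F5 | step 6 | 1-[4,5-dichloro-1-(4-methylbenzenesulfonyl)-1H-pyrrol-2-yl]prop-2-yn-1-ol (racemic) | C#CC(O)c1cc(Cl)c(Cl)n1S(=O)(=O)c1ccc(C)cc1
F6 | step 3 | methyl (2E)-3-methoxy-2-(4-methylpentyl)but-2-enoate | COC(=O)/C(CCCC(C)C)=C(\C)OC
F7 | step 3 | (1Z)-1,3-dimethoxy-2-(4-methylpentyl)-1-(trimethylsilyloxy)buta-1,3-diene (one geometry drawn) | C=C(OC)/C(CCCC(C)C)=C(/OC)O[Si](C)(C)C
F8 | step 3 | [4,5-dichloro-1-(4-methylbenzenesulfonyl)-1H-pyrrol-2-yl][4,6-dimethoxy-5-(4-methylpentyl)-6-(trimethylsilyloxy)cyclohexa-1,4-dien-1-yl]methanone (racemic, not isolated) | COC1=C(CCCC(C)C)C(OC)(O[Si](C)(C)C)C(C(=O)c2cc(Cl)c(Cl)n2S(=O)(=O)c2ccc(C)cc2)=CC1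
F9 | step 3 | [4,5-dichloro-1-(4-methylbenzenesulfonyl)-1H-pyrrol-2-yl][2-hydroxy-4-methoxy-3-(4-methylpentyl)phenyl]methanone | COc1ccc(C(=O)c2cc(Cl)c(Cl)n2S(=O)(=O)c2ccc(C)cc2)c(O)c1CCCC(C)C
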